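The readings come from a simulation for an exercise.

**The ceiling.** 60.0% of the substrate charged is where we expect target to stop in the new flask. We call this ceiling, c(coupling partner) charged over c(substrate) charged, and take coupling partner as the limiting reagent. We assume one coupling partner used per target made, so dividing the two rates removes time and leaves the ceiling.

| flask | substrate | coupling partner | free catalyst | remark |
|---|---|---|---|---|
| birch | 2.1 M | 0.90 M | 30 mM | run made earlier |
| alder | 1.5 M | 0.90 M | 15 mM | run made earlier |
| flask | 1.5 M | 0.900 M | 30 mM |  |

| run | time / d | target / % | substrate / % |
|---|---|---|---|
| birch | 0.833 | 42.9 | 56.4 |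
| birch | 1.67 | 41.4 | 57.2 |
| birch | 2.50 | 42.8 | 58.0 |
| birch | 3.00 | 40.9 | 58.0 |
| alder | 0.833 | 57.2 | 42.2 |
| alder | 1.67 | 60.2 | 41.0 |
| alder | 2.50 | 59.5 | 39.8 |
| alder | 3.00 | 59.6 | 38.8 |

(standard deviation of a reading: 1 percentage point)

- no earlier run changes the charge of coupling partner; that part of a forecast is a guess

1. apparent order in free catalyst when 20% of the substrate are converted (percent change of the rate of making target for one percent more free catalyst charged)
2. apparent order in coupling partner when 20% of the substrate are converted (percent change of the rate of making target for one percent more coupling partner charged)
3. factor on the rate of making target when 20% of the substrate are converted if free catalyst is charged twice over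

**First check.** For birch the ceiling is 42.9%, and its target readings average 42.0%.

**Next run.** The asked point, 20% conversion of substrate, lies a third of the way to the ceiling, and at that conversion we reckon c(coupling partner) at 0.600 M. The first target reading of alder, at 0.833 d, already stood at nearly all of its ceiling. So we keep the charges of the new flask and place its samples well before that time.

**The forecast.** It gives an order of 0.85 in free catalyst, 0.5 in coupling partner, and a factor of 1.8 for doubled free catalyst. Of the second it says: “The coupling-partner order is a pure guess”.

**The result.** The new flask gives 0.80, 0.34 and 1.69, so the forecast's order in coupling partner stands higher than the flask's, by a factor of 1.45.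

    substrate + free catalyst ⇌ catalyst intermediate A (K = 0.260 /M, k = 9.40 /M/h)
    coupling partner + catalyst intermediate A → catalyst intermediate B (k = 210 /M/h)
    catalyst intermediate B → by-product + catalyst intermediate C (k = 110 /h)
    catalyst intermediate C ⇌ free catalyst + target (K = 1.20 M, k = 110 /h)
    2 free catalyst ⇌ resting dimer, settled at all times (K = 16.0 /M)

**Where it stops.** In the new flask, the step from catalyst intermediate B to by-product and catalyst intermediate C has 99% of its turnover up to 3.00 d behind it at 0.600 d, far earlier than that end. At 1.50 d coupling partner stands at 0% of its charge and target at 59.4% against the ceiling of 60.0%, and at 3.00 d target still stands at 59.4%.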